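**Plan**

1. Retrosynthetic cuts: first the ten O‑benzyl bonds and the C8–Br bond of the flavan (helper groups). Then oxolane C2–C3 together with O1–C2, which releases 4‑benzyloxybenzaldehyde and an aryl‑alkyne silyl ether. Then the alkyne–aryl bond, C4–C5 (aldol), the diarylmethine C–aryl bond (conjugate addition) and the flavan C6–C bond.
2. Enabling feature: oxolane C2 carries the ring oxygen and an aryl group (an aldehyde‑level carbon), and its neighbour C3 carries an aroyl group. C2–C3 is therefore the bond of an aldol between an oxocarbenium ion and an aryl‑ketone enol. The enol is carried as a 2,4‑dibenzyloxyphenyl alkyne and C5–O as a silyl ether.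
3. Forward order: flavan unit (C2‑epimerised, benzylated, C8 blocked, C6 formylated) → acrylate → diarylmethine acid → imide → aldol (C4–C5) → terminal alkyne → aryl alkyne → Prins‑type closure of the oxolane, the only ring made → global hydrogenolysis.
4. Stereochemistry: flavan C3 comes from the natural product and flavan C2 from epimerisation. The diarylmethine is set by a rhodium/chiral‑diene catalyst. C4 and C5 are set by the oxazolidinone (syn aldol). C2 is set from C5 in the ring closure and C3 by equilibration.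

Key step: step 15

Assumption: (−)-epiafzelechin (2R,3R) is taken as the purchasable flavan‑3‑ol; the flavan unit of the target is (2S,3R), its C2 epimer, which is made in step 1.

Oxolane numbering: O1, C2 (4‑hydroxyphenyl), C3 (aroyl), C4 (diarylmethyl), C5 (2,4‑dihydroxyphenyl). Flav = (2S,3R)-3,5,7‑tris(benzyloxy)-2‑[4‑(benzyloxy)phenyl]-8‑bromochroman‑6‑yl.

**Route**

Step 1
Reactants: 1 (−)-epiafzelechin
Product: 2 (−)-afzelechin
Conditions: degassed aq. phosphate buffer (pH about 8), 90 °C, Ar; chromatography, recovered 1 recycled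
Reagents that add atoms: none
Why: Base‑induced C2 epimerisation of a flavan‑3‑ol, in which the 4'-phenoxide opens the pyran ring to a para‑quinone methide that recloses on either face while C3 is untouched, so the more stable 2,3‑trans epimer 2 should be the main partner of the equilibrium.

Step 2
Reactants: 2 (−)-afzelechin
Product: 4 tetra‑O‑benzyl‑(−)-afzelechin, via tri‑O‑benzyl ether 3 (not isolated)
Conditions: BnBr (3.3 equiv), K2CO3, DMF, rt; then NaH (1.5 equiv), BnBr (1.2 equiv), 0 °C → rt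
Reagents that add atoms: benzyl bromide BrCc1ccccc1
Why: Williamson ether synthesis in two stages, carbonate for the three phenols and NaH for the secondary alcohol, with no stereocentre touched.

Step 3
Reactants: 4 tetra‑O‑benzyl‑(−)-afzelechin
Product: 5 8‑bromo flavan
Conditions: NBS (1.0 equiv), CH2Cl2, −78 °C → rt
Reagents that add atoms: N‑bromosuccinimide O=C1CCC(=O)N1Br
Why: Electrophilic aromatic bromination, which in 5,7‑dialkoxyflavans takes the more accessible C8 first and so leaves C6 as the only free activated arene position.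

Step 4
Reactants: 5 8‑bromo flavan
Product: 7 flavan‑6‑carbaldehyde, via aryl iminium chloride 6 (not isolated)
Conditions: POCl3, DMF, 0 → 70 °C; then aq. NaOAc
Reagents that add atoms: N,N‑dimethylformamide CN(C)C=O; water O
Why: Vilsmeier–Haack formylation at C6, the one remaining position of ring A, activated by two ortho oxygens and one para oxygen.

Step 5
Reactants: 7 flavan‑6‑carbaldehyde
Product: 8 (E)-acrylate
Conditions: (EtO)2P(O)CH2CO2Et, NaH, THF, 0 °C → rt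
Reagents that add atoms: triethyl phosphonoacetate CCOC(=O)CP(=O)(OCC)OCC
Why: Horner–Wadsworth–Emmons olefination with a stabilised phosphonate, which should give the (E)-alkene.

Step 6
Reactants: 8 (E)-acrylate; 9 4‑benzyloxyphenylboronic acid
Product: 10 (3S)-diarylpropanoate
Conditions: [RhCl(C2H4)2]2 (3 mol %), (R,R)-Ph‑bod* [(1R,4R)-2,5‑diphenylbicyclo[2.2.2]octa‑2,5‑diene] (6.6 mol %), KOH (0.2 equiv), dioxane/H2O 10:1, 50 °C
Reagents that add atoms: none
Why: Hayashi–Miyaura asymmetric 1,4‑addition, in which the chiral diene on rhodium decides the face of the acrylate that receives the aryl group, so the diarylmethine centre is set by the catalyst (the (R,R) ligand is the one predicted by the usual enoate model; its antipode is available if the sense proves opposite).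

Step 7
Reactants: 10 (3S)-diarylpropanoate
Product: 11 (3S)-diarylpropanoic acid
Conditions: LiOH·H2O, THF/MeOH/H2O, 40 °C; then 1 M HCl
Reagents that add atoms: lithium hydroxide [Li+].[OH-]
Why: Ester saponification; the β‑stereocentre is not acidic and is kept.

Step 8
Reactants: 11 (3S)-diarylpropanoic acid; 12 (S)-4‑benzyloxazolidin‑2‑one
Product: 14 N‑acyl oxazolidinone, via pivalic mixed anhydride 13 (not isolated)
Conditions: PivCl, Et3N, THF, −20 °C; then 12, LiCl, rt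
Reagents that add atoms: none
Why: N‑Acylation of the oxazolidinone through the mixed pivalic anhydride, attacked at the less hindered carbonyl.

Step 9
Reactants: 14 N‑acyl oxazolidinone; 15 2,4‑bis(benzyloxy)benzaldehyde
Product: 17 syn aldol, via dibutylboron (Z)-enolate 16 (not isolated)
Conditions: Bu2BOTf, iPr2NEt, CH2Cl2, −78 → 0 °C; 15, −78 → 0 °C; pH 7 buffer, MeOH, 30% H2O2, 0 °C
Reagents that add atoms: none
Why: Evans syn aldol, in which the (Z)-boron enolate reacts through a Zimmerman–Traxler chair on the face away from the benzyl group of the auxiliary, setting C4 and C5 syn (the later 4,5‑cis oxolane carbons) in the absolute sense needed.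

Step 10
Reactants: 17 syn aldol
Product: 18 TES ether
Conditions: TESOTf, 2,6‑lutidine, CH2Cl2, −78 → 0 °C
Reagents that add atoms: triethylsilyl trifluoromethanesulfonate CC[Si](CC)(CC)OS(=O)(=O)C(F)(F)F
Why: Silylation of the benzylic alcohol with a silyl triflate; the TES ether later serves as the latent oxocarbenium oxygen.

Step 11
Reactants: 18 TES ether
Product: 19 primary alcohol
Conditions: LiBH4, THF/MeOH, 0 °C
Reagents that add atoms: none
Why: Reductive removal of the oxazolidinone with lithium borohydride, which should give the primary alcohol without epimerisation at C4.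

Step 12
Reactants: 19 primary alcohol
Product: 21 terminal alkyne, via aldehyde 20 (not isolated)
Conditions: DMP, NaHCO3, CH2Cl2, 0 °C → rt; work‑up; crude 20, dimethyl (1‑diazo‑2‑oxopropyl)phosphonate, K2CO3, MeOH/THF, 0 °C → rt
Reagents that add atoms: dimethyl (1‑diazo‑2‑oxopropyl)phosphonate CC(=O)C(=[N+]=[N-])P(=O)(OC)OC
Why: Dess–Martin oxidation followed by Ohira–Bestmann homologation, with the α‑branched aldehyde used crude to limit epimerisation and the mild carbonate conditions leaving the TES ether in place.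

Step 13
Reactants: 22 1,3‑bis(benzyloxy)benzene
Product: 23 2,4‑bis(benzyloxy)-1‑iodobenzene
Conditions: NIS (1.0 equiv), CF3CO2H (cat.), MeCN, rt
Reagents that add atoms: N‑iodosuccinimide O=C1CCC(=O)N1I
Why: Electrophilic aromatic iodination para to one benzyloxy group and ortho to the other, the most activated and accessible position.

Step 14
Reactants: 21 terminal alkyne; 23 2,4‑bis(benzyloxy)-1‑iodobenzene
Product: 24 aryl alkyne
Conditions: PdCl2(PPh3)2 (3 mol %), CuI (5 mol %), Et3N/THF, rt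
Reagents that add atoms: none
Why: Sonogashira coupling, in which the aryl iodide reacts at room temperature while the hindered, electron‑rich C8 bromide of the flavan should stay untouched.

Step 15
Reactants: 24 aryl alkyne; 25 4‑benzyloxybenzaldehyde
Product: 29 protected target ketone, via oxocarbenium ion 26 (not isolated), via vinyl cation 27 (not isolated), via all‑cis ketone 28 (not isolated)
Conditions: 25 (1.5 equiv), TMSOTf (1.2 equiv), CH2Cl2, −78 → −40 °C; sat. aq. NaHCO3; crude, DBU (0.5 equiv), CH2Cl2, rt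
Reagents that add atoms: water O
Why: TMSOTf joins the silyl ether oxygen of 24 and aldehyde 25 to the (E)-oxocarbenium ion 26, whose carbon (C2) is attacked by the alkyne carbon remote from the aryl group (C3) to give the aryl‑stabilised vinyl cation 27; water at the quench turns 27 into the enol and then the ketone 28, and DBU equilibrates it to 29. The closest known reaction type is the TMSOTf‑promoted Prins‑type cyclisation of aryl‑substituted homopropargylic alcohols with aldehydes to 2,5‑cis 3‑acyl tetrahydrofurans, here run from the triethylsilyl ether, which forms oxocarbenium ions with aldehydes as in reductive etherification. The one ring formed, the oxolane, closes 5‑endo‑trig at the C=O+ bond and 5‑exo‑dig at the alkyne. C2 is controlled by C5, since in the envelope transition state the aryl groups on C2 and C5 both sit pseudo‑equatorial and the ring comes out 2,5‑cis. C3 arises on ketonisation, first by protonation on the free face (all‑cis 28) and then under thermodynamic control, because the C2 aryl group and the C4 substituent lie on one face and the aroyl group moves to the other; the same base would also correct C2 by reversible oxa‑Michael opening, as the target pattern is the most stable one for fixed C4 and C5. The step needs attack through C3 and not through the aryl‑bearing alkyne carbon, secured by the 2,4‑dibenzyloxyphenyl group that stabilises the vinyl cation, and it needs ring closure to outrun ionisation of the benzylic C5–O bond, for which the low temperature and the fully substituted, bromine‑blocked ring A (no free nucleophilic arene CH) are relied on.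

Step 16
Reactants: 29 protected target ketone
Product: 30 target
Conditions: H2 (1 atm), Pd(OH)2/C, Et3N (1.2 equiv), THF/MeOH, rt
Reagents that add atoms: none
Why: Hydrogenolysis of the ten benzyl ethers and of the aryl bromide over Pearlman's catalyst under mild conditions, with triethylamine taking up the hydrogen bromide.

**Compound list**

1 | (−)-epiafzelechin, (2R,3R)-2-(4-hydroxyphenyl)chromane-3,5,7-triol | c1c(O)cc2c(c1O)C[C@@H](O)[C@@H](c1ccc(O)cc1)O2 | starting material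
2 | (−)-afzelechin, (2S,3R)-2-(4-hydroxyphenyl)chromane-3,5,7-triol | c1c(O)cc2c(c1O)C[C@@H](O)[C@H](c1ccc(O)cc1)O2 | intermediate
3 | (2S,3R)-5,7-bis(benzyloxy)-2-[4-(benzyloxy)phenyl]chroman-3-ol | c5c(OCc7ccccc7)cc6c(c5OCc5ccccc5)C[C@@H](O)[C@H](c5ccc(OCc7ccccc7)cc5)O6 | intermediate
4 | (2S,3R)-3,5,7-tris(benzyloxy)-2-[4-(benzyloxy)phenyl]chromane | c5c(OCc7ccccc7)cc6c(c5OCc5ccccc5)C[C@@H](OCc5ccccc5)[C@H](c5ccc(OCc7ccccc7)cc5)O6 | intermediate
5 | (2S,3R)-3,5,7-tris(benzyloxy)-2-[4-(benzyloxy)phenyl]-8-bromochromane (Flav–H) | c5c(OCc7ccccc7)c(Br)c6c(c5OCc5ccccc5)C[C@@H](OCc5ccccc5)[C@H](c5ccc(OCc7ccccc7)cc5)O6 | intermediate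
6 | N-[(Flav)methylidene]-N-methylmethanaminium chloride | C[N+](C)=Cc5c(OCc7ccccc7)c(Br)c6c(c5OCc5ccccc5)C[C@@H](OCc5ccccc5)[C@H](c5ccc(OCc7ccccc7)cc5)O6.[Cl-] | intermediate
7 | (2S,3R)-3,5,7-tris(benzyloxy)-2-[4-(benzyloxy)phenyl]-8-bromochromane-6-carbaldehyde | O=Cc5c(OCc7ccccc7)c(Br)c6c(c5OCc5ccccc5)C[C@@H](OCc5ccccc5)[C@H](c5ccc(OCc7ccccc7)cc5)O6 | intermediate
8 | ethyl (E)-3-(Flav)prop-2-enoate | CCOC(=O)/C=C/c5c(OCc7ccccc7)c(Br)c6c(c5OCc5ccccc5)C[C@@H](OCc5ccccc5)[C@H](c5ccc(OCc7ccccc7)cc5)O6 | intermediate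
9 | [4-(benzyloxy)phenyl]boronic acid | OB(O)c1ccc(OCc2ccccc2)cc1 | starting material
10 | ethyl (3S)-3-[4-(benzyloxy)phenyl]-3-(Flav)propanoate | CCOC(=O)C[C@@H](c8ccc(OCc9ccccc9)cc8)c5c(OCc7ccccc7)c(Br)c6c(c5OCc5ccccc5)C[C@@H](OCc5ccccc5)[C@H](c5ccc(OCc7ccccc7)cc5)O6 | intermediate
11 | (3S)-3-[4-(benzyloxy)phenyl]-3-(Flav)propanoic acid | OC(=O)C[C@@H](c8ccc(OCc9ccccc9)cc8)c5c(OCc7ccccc7)c(Br)c6c(c5OCc5ccccc5)C[C@@H](OCc5ccccc5)[C@H](c5ccc(OCc7ccccc7)cc5)O6 | intermediate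
12 | (S)-4-benzyloxazolidin-2-one | O=C1N[C@@H](Cc2ccccc2)CO1 | starting material
13 | mixed anhydride of acid 11 and pivalic acid | CC(C)(C)C(=O)OC(=O)C[C@@H](c8ccc(OCc9ccccc9)cc8)c5c(OCc7ccccc7)c(Br)c6c(c5OCc5ccccc5)C[C@@H](OCc5ccccc5)[C@H](c5ccc(OCc7ccccc7)cc5)O6 | intermediate
14 | (4S)-4-benzyl-3-[(3S)-3-[4-(benzyloxy)phenyl]-3-(Flav)propanoyl]oxazolidin-2-one | O=C1OC[C@H](Cc2ccccc2)N1C(=O)C[C@@H](c8ccc(OCc9ccccc9)cc8)c5c(OCc7ccccc7)c(Br)c6c(c5OCc5ccccc5)C[C@@H](OCc5ccccc5)[C@H](c5ccc(OCc7ccccc7)cc5)O6 | intermediate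
15 | 2,4-bis(benzyloxy)benzaldehyde | O=Cc1ccc(OCc2ccccc2)cc1OCc1ccccc1 | starting material
16 | dibutylboron (Z)-enolate of imide 14 | CCCCB(CCCC)O/C(N1C(=O)OC[C@@H]1Cc1ccccc1)=C\[C@@H](c8ccc(OCc9ccccc9)cc8)c5c(OCc7ccccc7)c(Br)c6c(c5OCc5ccccc5)C[C@@H](OCc5ccccc5)[C@H](c5ccc(OCc7ccccc7)cc5)O6 | intermediate
17 | (4S)-4-benzyl-3-{(2S,3S)-3-[2,4-bis(benzyloxy)phenyl]-2-[(S)-[4-(benzyloxy)phenyl](Flav)methyl]-3-hydroxypropanoyl}oxazolidin-2-one | O=C1OC[C@H](Cc2ccccc2)N1C(=O)[C@@H]([C@@H](c8ccc(OCc9ccccc9)cc8)c5c(OCc7ccccc7)c(Br)c6c(c5OCc5ccccc5)C[C@@H](OCc5ccccc5)[C@H](c5ccc(OCc7ccccc7)cc5)O6)[C@H](O)c8ccc(OCc9ccccc9)cc8OCc8ccccc8 | intermediate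
18 | triethylsilyl ether of aldol 17 (all centres as in 17) | O=C1OC[C@H](Cc2ccccc2)N1C(=O)[C@@H]([C@@H](c8ccc(OCc9ccccc9)cc8)c5c(OCc7ccccc7)c(Br)c6c(c5OCc5ccccc5)C[C@@H](OCc5ccccc5)[C@H](c5ccc(OCc7ccccc7)cc5)O6)[C@H](O[Si](CC)(CC)CC)c8ccc(OCc9ccccc9)cc8OCc8ccccc8 | intermediate
19 | (2R,3S)-3-[2,4-bis(benzyloxy)phenyl]-2-[(S)-[4-(benzyloxy)phenyl](Flav)methyl]-3-(triethylsilyloxy)propan-1-ol | OC[C@@H]([C@@H](c8ccc(OCc9ccccc9)cc8)c5c(OCc7ccccc7)c(Br)c6c(c5OCc5ccccc5)C[C@@H](OCc5ccccc5)[C@H](c5ccc(OCc7ccccc7)cc5)O6)[C@H](O[Si](CC)(CC)CC)c8ccc(OCc9ccccc9)cc8OCc8ccccc8 | intermediate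
20 | (2S,3S)-3-[2,4-bis(benzyloxy)phenyl]-2-[(S)-[4-(benzyloxy)phenyl](Flav)methyl]-3-(triethylsilyloxy)propanal | O=C[C@@H]([C@@H](c8ccc(OCc9ccccc9)cc8)c5c(OCc7ccccc7)c(Br)c6c(c5OCc5ccccc5)C[C@@H](OCc5ccccc5)[C@H](c5ccc(OCc7ccccc7)cc5)O6)[C@H](O[Si](CC)(CC)CC)c8ccc(OCc9ccccc9)cc8OCc8ccccc8 | intermediate
21 | {[(1S,2R)-1-[2,4-bis(benzyloxy)phenyl]-2-[(S)-[4-(benzyloxy)phenyl](Flav)methyl]but-3-yn-1-yl]oxy}triethylsilane | C#C[C@@H]([C@@H](c8ccc(OCc9ccccc9)cc8)c5c(OCc7ccccc7)c(Br)c6c(c5OCc5ccccc5)C[C@@H](OCc5ccccc5)[C@H](c5ccc(OCc7ccccc7)cc5)O6)[C@H](O[Si](CC)(CC)CC)c8ccc(OCc9ccccc9)cc8OCc8ccccc8 | intermediate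
22 | 1,3-bis(benzyloxy)benzene | c1cc(OCc2ccccc2)cc(OCc2ccccc2)c1 | starting material
23 | 2,4-bis(benzyloxy)-1-iodobenzene | Ic1ccc(OCc2ccccc2)cc1OCc1ccccc1 | intermediate
24 | {[(1S,2R)-1,4-bis[2,4-bis(benzyloxy)phenyl]-2-[(S)-[4-(benzyloxy)phenyl](Flav)methyl]but-3-yn-1-yl]oxy}triethylsilane | C(#Cc2ccc(OCc3ccccc3)cc2OCc2ccccc2)[C@@H]([C@@H](c8ccc(OCc9ccccc9)cc8)c5c(OCc7ccccc7)c(Br)c6c(c5OCc5ccccc5)C[C@@H](OCc5ccccc5)[C@H](c5ccc(OCc7ccccc7)cc5)O6)[C@H](O[Si](CC)(CC)CC)c8ccc(OCc9ccccc9)cc8OCc8ccccc8 | intermediate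
25 | 4-(benzyloxy)benzaldehyde | O=Cc1ccc(OCc2ccccc2)cc1 | starting material
26 | (E)-O-alkyl oxocarbenium triflate formed from the C5 oxygen of 24 and aldehyde 25 | C(#Cc2ccc(OCc3ccccc3)cc2OCc2ccccc2)[C@@H]([C@@H](c8ccc(OCc9ccccc9)cc8)c5c(OCc7ccccc7)c(Br)c6c(c5OCc5ccccc5)C[C@@H](OCc5ccccc5)[C@H](c5ccc(OCc7ccccc7)cc5)O6)[C@H](/[O+]=C/c2ccc(OCc3ccccc3)cc2)c8ccc(OCc9ccccc9)cc8OCc8ccccc8.[O-]S(=O)(=O)C(F)(F)F | intermediate
27 | 2,5-cis oxolane with exocyclic aryl vinyl cation on C3 (triflate) | [C+](c2ccc(OCc3ccccc3)cc2OCc2ccccc2)=C1[C@@H]([C@@H](c8ccc(OCc9ccccc9)cc8)c5c(OCc7ccccc7)c(Br)c6c(c5OCc5ccccc5)C[C@@H](OCc5ccccc5)[C@H](c5ccc(OCc7ccccc7)cc5)O6)[C@@H](c8ccc(OCc9ccccc9)cc8OCc8ccccc8)O[C@H]1c2ccc(OCc3ccccc3)cc2.[O-]S(=O)(=O)C(F)(F)F | intermediate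
28 | all-cis ketone, (2R,3S,4R,5S) C3 epimer of 29 | O=C(c2ccc(OCc3ccccc3)cc2OCc2ccccc2)[C@H]1[C@@H]([C@@H](c8ccc(OCc9ccccc9)cc8)c5c(OCc7ccccc7)c(Br)c6c(c5OCc5ccccc5)C[C@@H](OCc5ccccc5)[C@H](c5ccc(OCc7ccccc7)cc5)O6)[C@@H](c8ccc(OCc9ccccc9)cc8OCc8ccccc8)O[C@H]1c2ccc(OCc3ccccc3)cc2 | intermediate
29 | [(2R,3R,4R,5S)-5-[2,4-bis(benzyloxy)phenyl]-2-[4-(benzyloxy)phenyl]-4-[(S)-[4-(benzyloxy)phenyl](Flav)methyl]oxolan-3-yl][2,4-bis(benzyloxy)phenyl]methanone | O=C(c2ccc(OCc3ccccc3)cc2OCc2ccccc2)[C@@H]1[C@@H]([C@@H](c8ccc(OCc9ccccc9)cc8)c5c(OCc7ccccc7)c(Br)c6c(c5OCc5ccccc5)C[C@@H](OCc5ccccc5)[C@H](c5ccc(OCc7ccccc7)cc5)O6)[C@@H](c8ccc(OCc9ccccc9)cc8OCc8ccccc8)O[C@H]1c2ccc(OCc3ccccc3)cc2 | intermediate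
30 | [(2R,3R,4R,5S)-5-(2,4-dihydroxyphenyl)-2-(4-hydroxyphenyl)-4-{(S)-(4-hydroxyphenyl)[(2S,3R)-3,5,7-trihydroxy-2-(4-hydroxyphenyl)chroman-6-yl]methyl}oxolan-3-yl](2,4-dihydroxyphenyl)methanone | O=C(c1ccc(O)cc1O)[C@@H]1[C@@H]([C@@H](c2ccc(O)cc2)c2c(O)cc3c(c2O)C[C@@H](O)[C@H](c2ccc(O)cc2)O3)[C@@H](c2ccc(O)cc2O)O[C@H]1c1ccc(O)cc1 | target

**Step count and risks**

Total step count: 16. Longest linear sequence: 15 steps (steps 1–12 and 14–16; step 13 is a side branch).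

Steps most likely to fail:

1. Step 15. The benzylic C5–O bond, activated by the 2,4‑dibenzyloxyphenyl group, may ionise before ring closure, with loss of the C5 configuration or fragmentation. The vinyl cation may also collapse by alkyne–carbonyl metathesis instead of hydration. Fallback, from 24: gold‑catalysed hydration ((Ph3P)AuNTf2, aqueous dioxane) should give the γ‑silyloxy aryl ketone F1. Its lithium enolate (LiHMDS, THF, −78 °C) is condensed with 25 and the aldol dehydrated (MsCl, Et3N, then DBU) to the 2‑benzylidene ketone F2, either alkene isomer serving. Et3N·3HF removes the silyl group to give the hydroxy enone F3, which DBU should close by 5‑exo‑trig oxa‑Michael addition under thermodynamic control. The route is rejoined at 29.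

2. Step 6. Insertion of the twisted, doubly ortho‑substituted acrylate into the aryl–rhodium bond may be slow, so that protodeboronation of 9 wins and facial control is weak. Fallback, from 8: saponification (LiOH) gives the acrylic acid F4. Acylation (PivCl, Et3N; lithiated (R)-4‑phenyloxazolidin‑2‑one) gives the N‑enoyl imide F5. 4‑Benzyloxyphenylmagnesium bromide with CuBr·SMe2 should add to the magnesium‑chelated s‑cis imide on the face away from the phenyl group to give the adduct F6. LiOH/H2O2 cleaves the auxiliary, and the route is rejoined at acid 11.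

3. Step 16. Over‑reduction may occur before all ten benzyl ethers and the bromide are gone: hydrogenolysis of the benzylic C–O bonds of the oxolane or flavan, or reduction of the aryl ketone. Fallback, from 29: radical debromination (Bu3SnH, AIBN, toluene, 80 °C) gives the bromine‑free decabenzyl ether F7. BCl3 with pentamethylbenzene as benzyl‑cation scavenger (CH2Cl2, −78 °C) then cleaves the benzyl ethers without hydrogen and gives the target 30.

Further compounds
F1 | step 15 | 1-[2,4-bis(benzyloxy)phenyl]-4-[2,4-bis(benzyloxy)phenyl]-3-[(S)-[4-(benzyloxy)phenyl](Flav)methyl]-4-(triethylsilyloxy)butan-1-one (C3, C4 as in 24) | O=C(c2ccc(OCc3ccccc3)cc2OCc2ccccc2)C[C@@H]([C@@H](c8ccc(OCc9ccccc9)cc8)c5c(OCc7ccccc7)c(Br)c6c(c5OCc5ccccc5)C[C@@H](OCc5ccccc5)[C@H](c5ccc(OCc7ccccc7)cc5)O6)[C@H](O[Si](CC)(CC)CC)c8ccc(OCc9ccccc9)cc8OCc8ccccc8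
F2 | step 15 | 2-[4-(benzyloxy)benzylidene] derivative of ketone F1 (alkene geometry open) | O=C(c2ccc(OCc3ccccc3)cc2OCc2ccccc2)C(=Cc2ccc(OCc3ccccc3)cc2)[C@@H]([C@@H](c8ccc(OCc9ccccc9)cc8)c5c(OCc7ccccc7)c(Br)c6c(c5OCc5ccccc5)C[C@@H](OCc5ccccc5)[C@H](c5ccc(OCc7ccccc7)cc5)O6)[C@H](O[Si](CC)(CC)CC)c8ccc(OCc9ccccc9)cc8OCc8ccccc8
F3 | step 15 | free C4 alcohol of enone F2 | O=C(c2ccc(OCc3ccccc3)cc2OCc2ccccc2)C(=Cc2ccc(OCc3ccccc3)cc2)[C@@H]([C@@H](c8ccc(OCc9ccccc9)cc8)c5c(OCc7ccccc7)c(Br)c6c(c5OCc5ccccc5)C[C@@H](OCc5ccccc5)[C@H](c5ccc(OCc7ccccc7)cc5)O6)[C@H](O)c8ccc(OCc9ccccc9)cc8OCc8ccccc8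
F4 | step 6 | (E)-3-(Flav)prop-2-enoic acid | OC(=O)/C=C/c5c(OCc7ccccc7)c(Br)c6c(c5OCc5ccccc5)C[C@@H](OCc5ccccc5)[C@H](c5ccc(OCc7ccccc7)cc5)O6
F5 | step 6 | (4R)-3-[(E)-3-(Flav)prop-2-enoyl]-4-phenyloxazolidin-2-one | O=C1OC[C@@H](c2ccccc2)N1C(=O)/C=C/c5c(OCc7ccccc7)c(Br)c6c(c5OCc5ccccc5)C[C@@H](OCc5ccccc5)[C@H](c5ccc(OCc7ccccc7)cc5)O6
F6 | step 6 | (4R)-3-[(3S)-3-[4-(benzyloxy)phenyl]-3-(Flav)propanoyl]-4-phenyloxazolidin-2-one | O=C1OC[C@@H](c2ccccc2)N1C(=O)C[C@@H](c8ccc(OCc9ccccc9)cc8)c5c(OCc7ccccc7)c(Br)c6c(c5OCc5ccccc5)C[C@@H](OCc5ccccc5)[C@H](c5ccc(OCc7ccccc7)cc5)O6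
F7 | step 16 | debrominated analogue of 29 (decabenzyl ether of the target) | O=C(c2ccc(OCc3ccccc3)cc2OCc2ccccc2)[C@@H]1[C@@H]([C@@H](c8ccc(OCc9ccccc9)cc8)c5c(OCc7ccccc7)cc6c(c5OCc5ccccc5)C[C@@H](OCc5ccccc5)[C@H](c5ccc(OCc7ccccc7)cc5)O6)[C@@H](c8ccc(OCc9ccccc9)cc8OCc8ccccc8)O[C@H]1c2ccc(OCc3ccccc3)cc2
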